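## Retrosynthetic overview

Atom labels used throughout: C6 = lactone carbinol, C7 = ring-fusion CH, C8 = isobutyrate carbinol, C11/C12/C13 = lactone C(=CH2)C=O, C1=C10 = ring alkene, C14/C15 = the CH2OH carbons on C10/C4.

1. Target 25 ⇐ allylboronate 22 (last step): the lactol is unmasked and C6–C7 closes by intramolecular allylboration (ten-membered carbocycle first); the O6-borate then closes the γ-lactone in the same flask. C6 and C7 are set here.
2. 22 ⇐ ynoate 19 by syn-hydroalumination and ICH2Bpin trapping (puts C8 cis to CO2Me); 19 ⇐ aldehyde 15 + methyl propiolate (Zn–ProPhenol sets C8) with isobutyrylation in the same flask.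
3. 15 ⇐ acid 11 (conjugated CO2H → CH2OTES, CH2CO2Me → CH2CHO); 11 ⇐ alkene 9 + 4-methyl itaconate by cross-metathesis (sets the C1=C10 geometry).
4. 9 ⇐ butyrolactone 7 ⇐ Evans alkylation of a hex-5-enoyl imide with tert-butyl bromoacetate (sets C4).

Assumption: the acetal/lactol carbon of the tetrahydrofuran intermediates (later C6) is carried as an epimer mixture and drawn without configuration; the ProPhenol antipode in step 9 is the one that gives the (R)-carbinol, written here as (S,S).

## Route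

Step 1
Reactants: 1 (S)-4-benzyloxazolidin-2-one; 2 hex-5-enoyl chloride
Product: 3 (S)-4-benzyl-3-(hex-5-enoyl)oxazolidin-2-one
Conditions: n-BuLi, THF, −78 °C; then 2, −78 → 0 °C
Reagents that add atoms: none
Why: N-acylation of the lithiated Evans auxiliary by an acid chloride is fast and clean, and no stereocentre is formed.

Step 2
Reactants: 3; 4 tert-butyl bromoacetate
Product: 5 tert-butyl (R)-3-[(S)-4-benzyl-2-oxooxazolidine-3-carbonyl]hept-6-enoate
Conditions: NaHMDS, THF, −78 °C; then 4, −78 → −40 °C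
Reagents that add atoms: none
Why: Evans asymmetric alkylation: the chelated (Z)-sodium enolate is alkylated by the reactive α-bromo ester on the face away from the benzyl group, which sets C4 as R.

Step 3
Reactants: 5
Product: 7 (R)-4-(but-3-en-1-yl)dihydrofuran-2(3H)-one, via hydroxy ester 6 (not isolated)
Conditions: LiBH4, H2O (1 equiv), Et2O, 0 °C; then HCl (4 M in dioxane), rt
Reagents that add atoms: none
Why: Reductive cleavage of the imide by LiBH4 spares the tert-butyl ester, and acidolysis of that ester then lactonises onto the new primary alcohol without touching C4.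

Step 4
Reactants: 7
Product: 9 (4R)-4-(but-3-en-1-yl)-2-methoxytetrahydrofuran, via lactol 8 (not isolated)
Conditions: DIBAL-H, CH2Cl2, −78 °C; then MeOH, HCl (4 M in dioxane), −78 °C → rt
Reagents that add atoms: methanol (CO)
Why: DIBAL-H half-reduction of a γ-lactone stops at the aluminium lactolate, and Fischer-type acetalisation stores the future C6 aldehyde and the C15 oxygen together in one acid-labile ring.

Step 5
Reactants: 9; 10 4-methyl hydrogen itaconate (4-methoxy-2-methylidene-4-oxobutanoic acid)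
Product: 11 (E)-2-(2-methoxy-2-oxoethyl)-5-[(3R)-5-methoxytetrahydrofuran-3-yl]pent-2-enoic acid
Conditions: Hoveyda–Grubbs II (5 mol%), 10 (3 equiv), CH2Cl2, 40 °C
Reagents that add atoms: none
Why: Olefin cross-metathesis of a terminal alkene with a 1,1-disubstituted acrylic acid gives, as with methacrylates, the conjugated trisubstituted alkene with the chain trans to the carboxyl, which is the C1=C10 geometry of the target.

Step 6
Reactants: 11
Product: 13 methyl (E)-3-(hydroxymethyl)-6-[(3R)-5-methoxytetrahydrofuran-3-yl]hex-3-enoate, via mixed anhydride 12 (not isolated)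
Conditions: i-BuOCOCl, N-methylmorpholine, THF, −15 °C; then NaBH4, H2O, −15 → 0 °C
Reagents that add atoms: none
Why: Mixed carbonic anhydride activation followed by NaBH4 reduces only the conjugated carboxyl (1,2-reduction to the allylic alcohol) and leaves the methyl ester, the acetal and the alkene geometry alone.

Step 7
Reactants: 13
Product: 14 methyl (E)-6-[(3R)-5-methoxytetrahydrofuran-3-yl]-3-{[(triethylsilyl)oxy]methyl}hex-3-enoate
Conditions: TESCl, imidazole, CH2Cl2, 0 °C
Reagents that add atoms: chlorotriethylsilane (CC[Si](Cl)(CC)CC)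
Why: Silylation of the primary allylic alcohol is done at once so that 13 cannot lactonise onto its ester, and TES is chosen because it is lost in the acid stage of step 11.

Step 8
Reactants: 14
Product: 15 (E)-6-[(3R)-5-methoxytetrahydrofuran-3-yl]-3-{[(triethylsilyl)oxy]methyl}hex-3-enal
Conditions: DIBAL-H (1.05 equiv), CH2Cl2, −78 °C; Rochelle salt work-up; used at once
Reagents that add atoms: none
Why: Partial DIBAL-H reduction: the tetrahedral aluminate of the unhindered methyl ester is stable at −78 °C and releases the β,γ-unsaturated aldehyde only on work-up.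

Step 9
Reactants: 15; 16 methyl propiolate; 17 isobutyric anhydride
Product: 19 methyl (4R,6E)-4-(isobutyryloxy)-9-[(3R)-5-methoxytetrahydrofuran-3-yl]-6-{[(triethylsilyl)oxy]methyl}non-6-en-2-ynoate, via zinc alkoxide 18 (not isolated)
Conditions: (S,S)-ProPhenol (20 mol%), Me2Zn (3 equiv), Ph3P=O (40 mol%), PhMe, 4 °C; then 17, DMAP (cat.), 0 °C → rt; aq. NH4Cl work-up
Reagents that add atoms: none
Why: Trost's dinuclear Zn–ProPhenol alkynylation adds the zinc acetylide of 16 to one face of the aldehyde under catalyst control (C8, R), and the zinc alkoxide is acylated in the same flask.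

Step 10
Reactants: 19; 20 2-(iodomethyl)-4,4,5,5-tetramethyl-1,3,2-dioxaborolane
Product: 22 methyl (2Z,4R,6E)-4-(isobutyryloxy)-9-[(3R)-5-methoxytetrahydrofuran-3-yl]-2-[(4,4,5,5-tetramethyl-1,3,2-dioxaborolan-2-yl)methyl]-6-{[(triethylsilyl)oxy]methyl}nona-2,6-dienoate, via vinylalane 21 (not isolated)
Conditions: DIBAL-H (1.3 equiv), HMPA, THF, 0 °C; then 20, 0 °C → rt; aq. NaHCO3/Rochelle salt work-up
Reagents that add atoms: none
Why: Tsuda–Saegusa conjugate syn-hydroalumination of the ynoate (H to C7, Al to C11) and C-alkylation by the iodomethylboronate on the side away from C8 (Hall's allylboronate synthesis) place C8 cis to CO2Me, the geometry needed for an anti allylboration.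

Step 11
Reactants: 22
Product: 25 (3aS,4R,6E,10R,11aR)-6,10-bis(hydroxymethyl)-3-methylene-2-oxo-2,3,3a,4,5,8,9,10,11,11a-decahydrocyclodeca[b]furan-4-yl isobutyrate, via lactol boronate 23 (not isolated), via ring-closed borate 24 (not isolated)
Conditions: AcOH/THF/H2O (3:1:1), 40 °C; evaporate; Sc(OTf)3 (20 mol%), CH2Cl2 (1 mM), rt; then p-TsOH·H2O (cat.), rt
Reagents that add atoms: water (O)
Why: Proposed new method: aqueous acid frees the lactol (latent C6 aldehyde) and the C14 alcohol, and the ring-open hydroxy aldehyde then undergoes a Sc(OTf)3-catalysed intramolecular Type I allylboration through a chair transition state with C5 and C8 both equatorial (C8 is trans to CH2B), which gives the 6,7-anti adduct, while A(1,3) strain with the cis ester holds H8 in the alkene plane so that C6 bonds to the C7 face anti to the tether carbon C9 (6R,7S), and the O6-borate then acylates itself with the neighbouring methyl ester to close the trans-fused α-methylene-γ-lactone, so the ten-membered carbocycle and the lactone form in one flask; the closest known reactions are Hall's Lewis-acid-catalysed allylboration/lactonisation of 2-alkoxycarbonyl allylboronates with aldehydes and the chromium- or boron-mediated ten-membered allylation macrocyclisations used for germacranolides.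

## Compound list

1 | (S)-4-benzyloxazolidin-2-one | O=C1OC[C@H](Cc2ccccc2)N1 | starting material
2 | hex-5-enoyl chloride | C=CCCCC(=O)Cl | starting material
3 | (S)-4-benzyl-3-(hex-5-enoyl)oxazolidin-2-one | C=CCCCC(=O)N1[C@@H](Cc2ccccc2)COC1=O | intermediate
4 | tert-butyl bromoacetate | BrCC(=O)OC(C)(C)C | starting material
5 | tert-butyl (R)-3-[(S)-4-benzyl-2-oxooxazolidine-3-carbonyl]hept-6-enoate | C=CCC[C@H](CC(=O)OC(C)(C)C)C(=O)N1[C@@H](Cc2ccccc2)COC1=O | intermediate
6 | tert-butyl (R)-3-(hydroxymethyl)hept-6-enoate | C=CCC[C@H](CC(=O)OC(C)(C)C)CO | intermediate (not isolated)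
7 | (R)-4-(but-3-en-1-yl)dihydrofuran-2(3H)-one | C=CCC[C@@H]1CC(=O)OC1 | intermediate
8 | (4R)-4-(but-3-en-1-yl)tetrahydrofuran-2-ol, anomer mixture | C=CCC[C@@H]1CC(O)OC1 | intermediate (not isolated)
9 | (4R)-4-(but-3-en-1-yl)-2-methoxytetrahydrofuran, anomer mixture | C=CCC[C@@H]1CC(OC)OC1 | intermediate
10 | 4-methyl hydrogen itaconate (4-methoxy-2-methylidene-4-oxobutanoic acid) | C=C(CC(=O)OC)C(=O)O | starting material
11 | (E)-2-(2-methoxy-2-oxoethyl)-5-[(3R)-5-methoxytetrahydrofuran-3-yl]pent-2-enoic acid | OC(=O)/C(CC(=O)OC)=C/CC[C@@H]1CC(OC)OC1 | intermediate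
12 | isobutyl carbonic mixed anhydride of 11 | CC(C)COC(=O)OC(=O)/C(CC(=O)OC)=C/CC[C@@H]1CC(OC)OC1 | intermediate (not isolated)
13 | methyl (E)-3-(hydroxymethyl)-6-[(3R)-5-methoxytetrahydrofuran-3-yl]hex-3-enoate | OC/C(CC(=O)OC)=C/CC[C@@H]1CC(OC)OC1 | intermediate
14 | methyl (E)-6-[(3R)-5-methoxytetrahydrofuran-3-yl]-3-{[(triethylsilyl)oxy]methyl}hex-3-enoate | CC[Si](CC)(CC)OC/C(CC(=O)OC)=C/CC[C@@H]1CC(OC)OC1 | intermediate
15 | (E)-6-[(3R)-5-methoxytetrahydrofuran-3-yl]-3-{[(triethylsilyl)oxy]methyl}hex-3-enal | CC[Si](CC)(CC)OC/C(CC=O)=C/CC[C@@H]1CC(OC)OC1 | intermediate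
16 | methyl propiolate | C#CC(=O)OC | starting material
17 | isobutyric anhydride | CC(C)C(=O)OC(=O)C(C)C | starting material
18 | methylzinc alkoxide of methyl (4R,6E)-4-hydroxy-9-[(3R)-5-methoxytetrahydrofuran-3-yl]-6-{[(triethylsilyl)oxy]methyl}non-6-en-2-ynoate | CC[Si](CC)(CC)OC/C(C[C@@H](O[Zn]C)C#CC(=O)OC)=C/CC[C@@H]1CC(OC)OC1 | intermediate (not isolated)
19 | methyl (4R,6E)-4-(isobutyryloxy)-9-[(3R)-5-methoxytetrahydrofuran-3-yl]-6-{[(triethylsilyl)oxy]methyl}non-6-en-2-ynoate | CC[Si](CC)(CC)OC/C(C[C@@H](OC(=O)C(C)C)C#CC(=O)OC)=C/CC[C@@H]1CC(OC)OC1 | intermediate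
20 | 2-(iodomethyl)-4,4,5,5-tetramethyl-1,3,2-dioxaborolane | ICB1OC(C)(C)C(C)(C)O1 | starting material
21 | diisobutylaluminium vinylalane from 19 (Al on C11, H on C7, C8 cis to CO2Me) | CC[Si](CC)(CC)OC/C(C[C@@H](OC(=O)C(C)C)/C=C(/[Al](CC(C)C)CC(C)C)C(=O)OC)=C/CC[C@@H]1CC(OC)OC1 | intermediate (not isolated)
22 | methyl (2Z,4R,6E)-4-(isobutyryloxy)-9-[(3R)-5-methoxytetrahydrofuran-3-yl]-2-[(4,4,5,5-tetramethyl-1,3,2-dioxaborolan-2-yl)methyl]-6-{[(triethylsilyl)oxy]methyl}nona-2,6-dienoate | CC[Si](CC)(CC)OC/C(C[C@@H](OC(=O)C(C)C)/C=C(/CB1OC(C)(C)C(C)(C)O1)C(=O)OC)=C/CC[C@@H]2CC(OC)OC2 | intermediate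
23 | methyl (2Z,4R,6E)-9-[(3R)-5-hydroxytetrahydrofuran-3-yl]-6-(hydroxymethyl)-4-(isobutyryloxy)-2-[(4,4,5,5-tetramethyl-1,3,2-dioxaborolan-2-yl)methyl]nona-2,6-dienoate | OC/C(C[C@@H](OC(=O)C(C)C)/C=C(/CB1OC(C)(C)C(C)(C)O1)C(=O)OC)=C/CC[C@@H]2CC(O)OC2 | intermediate (not isolated)
24 | ring-closed seco ester: methyl 2-substituted acrylate on C7 of the cyclodecene, O6 as pinacol borate, 8-O-isobutyrate, configuration as in 25 | C=C(C(=O)OC)[C@H]1[C@H](OB2OC(C)(C)C(C)(C)O2)C[C@H](CO)CC/C=C(/CO)C[C@H]1OC(=O)C(C)C | intermediate (not isolated)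
25 | (3aS,4R,6E,10R,11aR)-6,10-bis(hydroxymethyl)-3-methylene-2-oxo-2,3,3a,4,5,8,9,10,11,11a-decahydrocyclodeca[b]furan-4-yl isobutyrate | C=C1C(=O)O[C@@H]2C[C@H](CO)CC/C=C(/CO)C[C@@H](OC(=O)C(C)C)[C@@H]12 | target

## Step count and risk

Total step count: 11. Longest linear sequence: 11 steps (1 → 25); all other inputs are purchased.

The three steps most likely to fail are steps 11, 10 and 5.

Step 11 is the weakest point: a ten-membered ring has to close by allylboration from a lactol that is mostly in its closed form, and oligomers or the wrong C7 epimer are possible. The fallback closes the two rings one after the other, the carbocycle by ring-closing metathesis; it sets out from 7 and 10 and comes back to the route at 25. Acid 10 is taken on its own through the chemistry of steps 6 to 10: the isobutyl carbonic mixed anhydride of 10 F1, methyl 3-(hydroxymethyl)but-3-enoate F2, methyl 3-{[(triethylsilyl)oxy]methyl}but-3-enoate F3, 3-{[(triethylsilyl)oxy]methyl}but-3-enal F4, the methylzinc alkoxide of the (R)-propargylic alcohol F5 (with 16), methyl (R)-4-(isobutyryloxy)-6-{[(triethylsilyl)oxy]methyl}hept-6-en-2-ynoate F6 (with 17), the vinylalane F7 and the (2Z)-allylboronate F8 (with 20). Lactone 7 is reduced with DIBAL-H to lactol 8, which is isolated here. Lactol 8 and F8 react under Sc(OTf)3 at 0.2 M through the open-chain borate F9 to the α-methylene lactone diene F10, in which the boronate geometry and the C8 centre control C6 and C7 as in step 11. Ring-closing metathesis (Hoveyda–Grubbs II, PhMe, 80 °C, 1 mM) joins the C1 vinyl and C10 methylene groups to the C14 triethylsilyl ether of the target F11, the ring enforcing the cis ring alkene, and AcOH/THF/H2O gives 25.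

Step 10 can fail because DIBAL-H may attack the isobutyrate or displace the propargylic ester (allene formation), or the aluminium species may alkylate poorly. The fallback replaces hydride addition and alkylation by hydrostannation and cross-coupling; it sets out from 19 and comes back at 22. Pd(PPh3)4-catalysed syn-hydrostannation with Bu3SnH (THF, 0 °C) gives the α-stannyl enoate F12 with C8 cis to the ester, iodine converts it with retention into the α-iodo enoate F13, and Negishi coupling with (pinacolboryl)methylzinc iodide F14 (from 20 and zinc dust) under Pd catalysis gives 22.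

Step 5 can fail because a 1,1-disubstituted, chelating acrylic acid is a sluggish metathesis partner and the free acid may disturb the methyl acetal. The fallback builds the same alkene by Wittig olefination; it sets out from 9 and comes back at 11. Ozonolysis of 9 (O3, CH2Cl2, −78 °C; PPh3) gives 3-[(3R)-5-methoxytetrahydrofuran-3-yl]propanal F15. The stabilised ylide 4-methoxy-4-oxo-2-(triphenylphosphoranylidene)butanoic acid F16, made by opening commercial 2-(triphenylphosphoranylidene)succinic anhydride with methanol, condenses with F15 (CH2Cl2, rt) to give 11 with the same E geometry.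

## Further compounds

F1 | step 11 | isobutyl carbonic mixed anhydride of 10 | C=C(CC(=O)OC)C(=O)OC(=O)OCC(C)C
F2 | step 11 | methyl 3-(hydroxymethyl)but-3-enoate | C=C(CO)CC(=O)OC
F3 | step 11 | methyl 3-{[(triethylsilyl)oxy]methyl}but-3-enoate | C=C(CO[Si](CC)(CC)CC)CC(=O)OC
F4 | step 11 | 3-{[(triethylsilyl)oxy]methyl}but-3-enal | C=C(CO[Si](CC)(CC)CC)CC=O
F5 | step 11 | methylzinc alkoxide of methyl (R)-4-hydroxy-6-{[(triethylsilyl)oxy]methyl}hept-6-en-2-ynoate | C=C(CO[Si](CC)(CC)CC)C[C@@H](O[Zn]C)C#CC(=O)OC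
F6 | step 11 | methyl (R)-4-(isobutyryloxy)-6-{[(triethylsilyl)oxy]methyl}hept-6-en-2-ynoate | C=C(CO[Si](CC)(CC)CC)C[C@@H](OC(=O)C(C)C)C#CC(=O)OC
F7 | step 11 | diisobutylaluminium vinylalane from F6 | C=C(CO[Si](CC)(CC)CC)C[C@@H](OC(=O)C(C)C)/C=C(/[Al](CC(C)C)CC(C)C)C(=O)OC
F8 | step 11 | methyl (2Z,4R)-4-(isobutyryloxy)-2-[(4,4,5,5-tetramethyl-1,3,2-dioxaborolan-2-yl)methyl]-6-{[(triethylsilyl)oxy]methyl}hepta-2,6-dienoate | C=C(CO[Si](CC)(CC)CC)C[C@@H](OC(=O)C(C)C)/C=C(/CB1OC(C)(C)C(C)(C)O1)C(=O)OC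
F9 | step 11 | open-chain O6 pinacol borate from 8 and F8 (acrylate on C7, configuration as in 25) | C=CCC[C@@H](CO)C[C@@H](OB1OC(C)(C)C(C)(C)O1)[C@H](C(=C)C(=O)OC)[C@H](OC(=O)C(C)C)CC(=C)CO[Si](CC)(CC)CC
F10 | step 11 | 1,10-seco diene lactone: trans α-methylene-γ-lactone with C1 vinyl and C10 methylene groups, 8-O-isobutyrate, 14-O-TES, configuration as in 25 | C=C1C(=O)O[C@H](C[C@H](CO)CCC=C)[C@H]1[C@H](OC(=O)C(C)C)CC(=C)CO[Si](CC)(CC)CC
F11 | step 11 | C14 triethylsilyl ether of 25 | C=C1C(=O)O[C@@H]2C[C@H](CO)CC/C=C(/CO[Si](CC)(CC)CC)C[C@@H](OC(=O)C(C)C)[C@@H]12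
F12 | step 10 | methyl (2E,4R,6E)-4-(isobutyryloxy)-9-[(3R)-5-methoxytetrahydrofuran-3-yl]-2-(tributylstannyl)-6-{[(triethylsilyl)oxy]methyl}nona-2,6-dienoate | CC[Si](CC)(CC)OC/C(C[C@@H](OC(=O)C(C)C)/C=C(/[Sn](CCCC)(CCCC)CCCC)C(=O)OC)=C/CC[C@@H]1CC(OC)OC1
F13 | step 10 | methyl (2E,4R,6E)-2-iodo-4-(isobutyryloxy)-9-[(3R)-5-methoxytetrahydrofuran-3-yl]-6-{[(triethylsilyl)oxy]methyl}nona-2,6-dienoate | CC[Si](CC)(CC)OC/C(C[C@@H](OC(=O)C(C)C)/C=C(/I)C(=O)OC)=C/CC[C@@H]1CC(OC)OC1
F14 | step 10 | (pinacolboryl)methylzinc iodide | I[Zn]CB1OC(C)(C)C(C)(C)O1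
F15 | step 5 | 3-[(3R)-5-methoxytetrahydrofuran-3-yl]propanal | O=CCC[C@@H]1CC(OC)OC1
F16 | step 5 | 4-methoxy-4-oxo-2-(triphenylphosphoranylidene)butanoic acid | COC(=O)CC(C(=O)O)=P(c1ccccc1)(c1ccccc1)c1ccccc1
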